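**Plan**

1. Numbering (elemane): ring B = C5–C10. C10 carries the vinyl group (C1=C2) and C14H2OH, C5 carries C4(=C3H2)–C15H2OAc, C8 carries OAc, and the lactone is O–C6, C7, C11(=C13H2), C12.
2. Retrosynthesis: the silyl group, the C15 acetate (via the allylic chloride), the C8 acetate, the C11=C13 methylene and the C8 carbinol are taken back to the 8-oxo-12,6-olide 17. Its C9 then regains a temporary carboxyl carbon, tied as a γ-lactone to O–C14 (15).
3. Ring B of 15 is cut at C8–C9 and C6–C7. C6–O and C8=O flank C7, which carries the C11–C12 acid chain, so C7–C8–C11–C12 is a succinate: C6–C7 is an aldol bond, C8–C9 a Dieckmann bond, and the O–C6/C12 lactone closes on acidification.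
4. Forward: 5-menthyloxybutenolide → conjugate addition (C5) → α-ethylidene lactone → deconjugative alkylation (quaternary C10) → reduction, relactonisation on O–C14 and oxidation to aldehyde 11 → aldol/Dieckmann/lactonisation (ring B, then the 12,6-lactone) → decarboxylation, adjustment of oxidation level, acetates.
5. Stereochemistry: the acetal carbon of the butenolide sets C5 (anti addition) and C10 (alkylation anti to C5). C6 follows by Felkin–Anh addition, C7 by equilibration to the trans-lactone, and C8 by hydride delivered from the axial C14–OH.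

Key step: step 7

Remark: (5S)-5-(d-menthyloxy)furan-2(5H)-one, made from (+)-menthol, is taken as a commercial compound like its antipode.

**Step 1**
Reactants: 1 (5S)-5-[(1S,2R,5S)-menthyloxy]furan-2(5H)-one; 2 isopropenylmagnesium bromide; 3 acetaldehyde
Product: 4 3-(1-hydroxyethyl)-4-isopropenyl-5-(d-menthyloxy)dihydrofuran-2(3H)-one (3,4-trans, 4,5-trans; both carbinol epimers)
Conditions: 2 (1.5 equiv), CuBr·SMe2 (10 mol %), THF, −78 °C; then 3, −78 °C; aq. NH4Cl
Reagents that add atoms: none
Why: Copper-catalysed conjugate addition of the Grignard reagent should occur anti to the menthyloxy group (setting C5), and the magnesium enolate is trapped by acetaldehyde anti to the new isopropenyl group (tandem conjugate addition–aldol).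

**Step 2**
Reactants: 4
Product: 6 (E)-3-ethylidene-4-isopropenyl-5-(d-menthyloxy)dihydrofuran-2(3H)-one, via mesylate 5 (not isolated)
Conditions: MsCl, Et3N, CH2Cl2, 0 °C; then DBU, rt
Reagents that add atoms: none
Why: Mesylation and E1cB elimination should give the conjugated α-ethylidene lactone, whose alkene geometry is of no consequence for step 3.

**Step 3**
Reactants: 6; 7 tert-butyl bromoacetate
Product: 8 tert-butyl 2-[4-isopropenyl-5-(d-menthyloxy)-2-oxo-3-vinyltetrahydrofuran-3-yl]acetate (acetate arm trans, vinyl cis to isopropenyl)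
Conditions: LiN(iPr)2, THF/DMPU, −78 °C; then 7, −78 to −40 °C
Reagents that add atoms: none
Why: γ-Deprotonation gives the extended enolate, which should be alkylated at the α-carbon anti to the neighbouring isopropenyl group (deconjugative alkylation), creating the quaternary C10 with the C9 arm trans to the C5 substituent.

**Step 4**
Reactants: 8
Product: 9 tert-butyl 3-ethenyl-3,4-bis(hydroxymethyl)-5-methylhex-5-enoate
Conditions: LiBH4, THF (MeOH, 1 equiv), 0 °C to rt
Reagents that add atoms: none
Why: LiBH4 should reduce the acyl-acetal lactone through the lactol to the diol with loss of menthol while the tert-butyl ester survives (chemoselective hydride reduction).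

**Step 5**
Reactants: 9
Product: 10 4-(1-hydroxy-3-methylbut-3-en-2-yl)-4-vinyldihydrofuran-2(3H)-one
Conditions: KOtBu (10 mol %), THF, 0 °C to rt
Reagents that add atoms: none
Why: Alkoxide-catalysed intramolecular transesterification should close the five-membered lactone on O–C14 (favoured over the six-membered lactone through O–C6 under equilibrating conditions, Thorpe–Ingold effect), which masks C14–OH and keeps C9 acidic.

**Step 6**
Reactants: 10
Product: 11 3-methyl-2-(5-oxo-3-vinyltetrahydrofuran-3-yl)but-3-enal
Conditions: Dess–Martin periodinane, CH2Cl2, 0 °C to rt; used at once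
Reagents that add atoms: none
Why: Dess–Martin oxidation of the primary alcohol is non-basic and should give the aldehyde without epimerising or conjugating the α-isopropenyl centre C5.

**Step 7**
Reactants: 11; 12 monomethyl succinate (4-methoxy-4-oxobutanoic acid)
Product: 15 tricyclic keto bis-lactone (8-oxo-13-norelema-1,3-dien-12,6-olide with the temporary C9-carboxyl closed on O-14), via aldol adduct 13 (not isolated), via hydroxy acid 14 (not isolated)
Conditions: 12 (1.3 equiv), LiN(iPr)2 (2.6 equiv), THF, −78 °C; add 11, −78 °C; then LiN(SiMe3)2 (2.2 equiv), −78 to 0 °C; then 2 M HCl, rt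
Reagents that add atoms: none
Why: The dilithium dianion of 12 (ester enolate at C7, inert carboxylate at C12) adds to the aldehyde carbon C6 of 11 as in the first stage of a Stobbe condensation, and LiN(SiMe3)2 then reversibly enolises the temporary γ-lactone at C9, whose enolate attacks the methyl ester carbon C8 in a Dieckmann condensation that is driven to completion by deprotonation of the β-keto lactone formed. The closest known reactions are the aldol addition of succinate half-ester dianions to aldehydes (paraconic acid synthesis) and the Dieckmann cyclisation of a lactone enolate onto an ester. Ring B closes by 6-exo-trig attack of C9 on C8, and the butanolide closes on acidification by 5-exo-trig attack of O–C6 on the C12 acid. C6 is set by Felkin–Anh addition anti to the quaternary C10 with isopropenyl as the medium group, C7 by the chelated enolate (being α to C8 it is equilibrated to the equatorial position in step 8), and C9 is held cis to C14 by the five-membered lactone and is erased in step 8. The step needs addition to the aldehyde to outrun its enolisation, and C-acylation at C9 instead of elimination across C6–C7. This is secured by the low temperature, by the non-leaving lithium alkoxide at C6 and carboxylate at C12, and by C9 being the only enolisable carbon that reaches C8 through a six-membered transition state.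

**Step 8**
Reactants: 15
Product: 17 14-hydroxy-8-oxo-13-norelema-1,3-dien-12,6-olide, via ring-opened keto diacid 16 (not isolated)
Conditions: LiOH, THF/H2O, 0 °C to rt; then 1 M HCl to pH 2, 40 °C
Reagents that add atoms: none
Why: Saponification opens the β-keto lactone (and reversibly the butanolide, during which C7 should settle equatorial), the free β-keto acid loses CO2 on acidification so that C9 becomes CH2 and C14–OH is freed, and the C6 hydroxy acid relactonises (ester hydrolysis–decarboxylation).

**Step 9**
Reactants: 17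
Product: 18 8α,14-dihydroxy-13-norelema-1,3-dien-12,6-olide
Conditions: Me4NBH(OAc)3, MeCN/AcOH, −30 °C
Reagents that add atoms: none
Why: In a hydroxyl-directed triacetoxyborohydride reduction the axial C14 hydroxymethyl group should bind boron and deliver hydride to the top face of the C8 ketone, giving the equatorial 8α-alcohol that external hydride, blocked by the same axial group, would not give.

**Step 10**
Reactants: 18
Product: 19 14-O-(tert-butyldimethylsilyl)-8α-hydroxy-13-norelema-1,3-dien-12,6-olide
Conditions: TBSCl (1.1 equiv), imidazole, DMF, 0 °C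
Reagents that add atoms: tert-butyldimethylsilyl chloride, CC(C)(C)[Si](C)(C)Cl
Why: The primary hydroxyl should be silylated faster than the secondary C8 hydroxyl (chemoselective silylation).

**Step 11**
Reactants: 19
Product: 22 14-O-TBS-8α-hydroxyelema-1,3,11(13)-trien-12,6-olide, via Mannich base 20 (not isolated), via ammonium iodide 21 (not isolated)
Conditions: LiN(iPr)2 (2.4 equiv), THF, −78 °C; CH2=NMe2+ I−, −78 °C to rt; then MeI, MeOH, rt; then aq. NaHCO3, CH2Cl2
Reagents that add atoms: N,N-dimethylmethyleneiminium iodide, C=[N+](C)C.[I-]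
Why: The lactone enolate (C8–OH carried as its lithium alkoxide) undergoes a Mannich reaction with the iminium salt, and quaternisation followed by elimination installs the exocyclic C11=C13 methylene (standard α-methylenation of butanolides).

**Step 12**
Reactants: 22
Product: 23 8α-acetoxy-14-O-TBS-elema-1,3,11(13)-trien-12,6-olide
Conditions: Ac2O, DMAP (cat.), pyridine, CH2Cl2, 0 °C to rt
Reagents that add atoms: acetic anhydride, CC(=O)OC(C)=O
Why: Acylation of the one remaining free (secondary) hydroxyl.

**Step 13**
Reactants: 23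
Product: 24 8α-acetoxy-15-chloro-14-O-TBS-elema-1,3,11(13)-trien-12,6-olide
Conditions: Ca(OCl)2, solid CO2, CH2Cl2/H2O, 0 °C
Reagents that add atoms: calcium hypochlorite, [Ca+2].[O-]Cl.[O-]Cl
Why: Ene-type chlorination by HOCl at the electron-rich 1,1-disubstituted isopropenyl alkene should give the 2-(chloromethyl)allyl group, because the vinyl group has no allylic hydrogen and the methylene lactone is electron-poor.

**Step 14**
Reactants: 24
Product: 25 8α,15-diacetoxy-14-O-TBS-elema-1,3,11(13)-trien-12,6-olide
Conditions: CsOAc, DMF, rt to 40 °C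
Reagents that add atoms: cesium acetate, [Cs+].CC(=O)[O-]
Why: SN2 displacement of the primary allylic chloride by acetate.

**Step 15**
Reactants: 25
Product: 26 8α,15-diacetoxy-14-hydroxyelema-1,3,11(13)-trien-12,6-olide (target)
Conditions: HF·pyridine, THF/pyridine, 0 °C to rt
Reagents that add atoms: none
Why: Fluoride cleaves the silyl ether under mildly acidic conditions that leave the acetates and the methylene lactone untouched (desilylation).

**Compound list**

1 | (5S)-5-[(1S,2R,5S)-menthyloxy]furan-2(5H)-one | O=C1O[C@H](O[C@H]2C[C@@H](C)CC[C@@H]2C(C)C)C=C1 | starting material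
2 | isopropenylmagnesium bromide | CC(=C)[Mg]Br | starting material
3 | acetaldehyde | CC=O | starting material
4 | 3-(1-hydroxyethyl)-4-isopropenyl-5-(d-menthyloxy)dihydrofuran-2(3H)-one | CC(O)[C@@H]1C(=O)O[C@H](O[C@H]2C[C@@H](C)CC[C@@H]2C(C)C)[C@H]1C(C)=C | intermediate
5 | mesylate of 4 | CC(OS(C)(=O)=O)[C@@H]1C(=O)O[C@H](O[C@H]2C[C@@H](C)CC[C@@H]2C(C)C)[C@H]1C(C)=C | intermediate (not isolated)
6 | (E)-3-ethylidene-4-isopropenyl-5-(d-menthyloxy)dihydrofuran-2(3H)-one | C/C=C1/C(=O)O[C@H](O[C@H]2C[C@@H](C)CC[C@@H]2C(C)C)[C@H]1C(C)=C | intermediate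
7 | tert-butyl bromoacetate | BrCC(=O)OC(C)(C)C | starting material
8 | tert-butyl 2-[4-isopropenyl-5-(d-menthyloxy)-2-oxo-3-vinyltetrahydrofuran-3-yl]acetate | C=C[C@]1(C(=O)O[C@H](O[C@H]2C[C@@H](C)CC[C@@H]2C(C)C)[C@H]1C(C)=C)CC(=O)OC(C)(C)C | intermediate
9 | tert-butyl 3-ethenyl-3,4-bis(hydroxymethyl)-5-methylhex-5-enoate | C=C[C@](CO)(CC(=O)OC(C)(C)C)[C@@H](CO)C(C)=C | intermediate
10 | 4-(1-hydroxy-3-methylbut-3-en-2-yl)-4-vinyldihydrofuran-2(3H)-one | C=C[C@@]1(COC(=O)C1)[C@@H](CO)C(C)=C | intermediate
11 | 3-methyl-2-(5-oxo-3-vinyltetrahydrofuran-3-yl)but-3-enal | C=C[C@@]1(COC(=O)C1)[C@@H](C=O)C(C)=C | intermediate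
12 | monomethyl succinate | COC(=O)CCC(=O)O | starting material
13 | aldol adduct (hydroxy acid methyl ester, shown as the free acid) | C=C[C@@]1(COC(=O)C1)[C@@H]([C@@H](O)[C@H](CC(=O)O)C(=O)OC)C(C)=C | intermediate (not isolated)
14 | Dieckmann product, hydroxy acid form | C=C[C@]1(COC3=O)[C@@H]3C(=O)[C@@H](CC(=O)O)[C@H](O)[C@H]1C(C)=C | intermediate (not isolated)
15 | tricyclic keto bis-lactone | C=C[C@]1(COC3=O)[C@@H]3C(=O)[C@H]2CC(=O)O[C@@H]2[C@H]1C(C)=C | intermediate
16 | ring-opened keto diacid | C=C[C@]1(CO)[C@@H](C(=O)O)C(=O)[C@@H](CC(=O)O)[C@H](O)[C@H]1C(C)=C | intermediate (not isolated)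
17 | 14-hydroxy-8-oxo-13-norelema-1,3-dien-12,6-olide | C=C[C@]1(CO)CC(=O)[C@H]2CC(=O)O[C@@H]2[C@H]1C(C)=C | intermediate
18 | 8α,14-dihydroxy-13-norelema-1,3-dien-12,6-olide | C=C[C@]1(CO)C[C@H](O)[C@H]2CC(=O)O[C@@H]2[C@H]1C(C)=C | intermediate
19 | 14-O-TBS-8α-hydroxy-13-norelema-1,3-dien-12,6-olide | C=C[C@]1(CO[Si](C)(C)C(C)(C)C)C[C@H](O)[C@H]2CC(=O)O[C@@H]2[C@H]1C(C)=C | intermediate
20 | Mannich base (11-dimethylaminomethyl lactone, both C11 epimers) | C=C[C@]1(CO[Si](C)(C)C(C)(C)C)C[C@H](O)[C@H]2C(CN(C)C)C(=O)O[C@@H]2[C@H]1C(C)=C | intermediate (not isolated)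
21 | ammonium iodide of 20 | C=C[C@]1(CO[Si](C)(C)C(C)(C)C)C[C@H](O)[C@H]2C(C[N+](C)(C)C)C(=O)O[C@@H]2[C@H]1C(C)=C.[I-] | intermediate (not isolated)
22 | 14-O-TBS-8α-hydroxyelema-1,3,11(13)-trien-12,6-olide | C=C[C@]1(CO[Si](C)(C)C(C)(C)C)C[C@H](O)[C@H]2C(=C)C(=O)O[C@@H]2[C@H]1C(C)=C | intermediate
23 | 8α-acetoxy-14-O-TBS-elema-1,3,11(13)-trien-12,6-olide | C=C[C@]1(CO[Si](C)(C)C(C)(C)C)C[C@H](OC(C)=O)[C@H]2C(=C)C(=O)O[C@@H]2[C@H]1C(C)=C | intermediate
24 | 8α-acetoxy-15-chloro-14-O-TBS-elema-1,3,11(13)-trien-12,6-olide | C=C[C@]1(CO[Si](C)(C)C(C)(C)C)C[C@H](OC(C)=O)[C@H]2C(=C)C(=O)O[C@@H]2[C@H]1C(=C)CCl | intermediate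
25 | 8α,15-diacetoxy-14-O-TBS-elema-1,3,11(13)-trien-12,6-olide | C=C[C@]1(CO[Si](C)(C)C(C)(C)C)C[C@H](OC(C)=O)[C@H]2C(=C)C(=O)O[C@@H]2[C@H]1C(=C)COC(C)=O | intermediate
26 | 8α,15-diacetoxy-14-hydroxyelema-1,3,11(13)-trien-12,6-olide | C=C[C@]1(CO)C[C@H](OC(C)=O)[C@H]2C(=C)C(=O)O[C@@H]2[C@H]1C(=C)COC(C)=O | target

**Totals and risks**

Total step count: 15. Longest linear sequence: 15 steps (from 1; compounds 2, 3, 7 and 12 are bought).

Steps most likely to fail:

- **Step 7.** The basic dianion may enolise the α-isopropenyl aldehyde (epimerisation at C5, migration of the isopropenyl double bond into conjugation), or the aldolate may revert before the second ring bond forms. The fallback sets out from 11 and uses a weakly basic zinc enolate: Reformatsky reaction with dimethyl 2-bromosuccinate and Zn (THF, 40 °C), followed by lactonisation of the zinc aldolate onto the distal ester, gives the paraconic ester F1. Ring B is then closed in a separate Dieckmann step (LiN(SiMe3)2, THF, −78 to 0 °C), which comes back to the route at 15.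

- **Step 9.** Hydride transfer from boron bound at the C14 oxygen may not reach C8, so that free hydride attacks the unhindered face and facial selectivity is lost to the axial 8β-alcohol. The fallback sets out from 17 and reaches the equatorial alcohol by inversion. TBSCl and imidazole give the silyl ether ketone F2. LiBH(sBu)3 (THF, −78 °C) attacks away from the axial C14 group and gives the axial alcohol F3. Its triflate F4 (Tf2O, pyridine, CH2Cl2, −20 °C) is displaced with inversion by KNO2 (18-crown-6, DMF, rt; Lattrell–Dax inversion), and hydrolysis of the nitrite ester on work-up comes back to the route at 19.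

- **Step 8.** Hydroxide may open ring B by retro-aldol cleavage of the β-hydroxy ketone, or eliminate the C6 oxygen, before the decarboxylation takes place. The fallback sets out from 15 and avoids aqueous base. Heating in allyl alcohol/toluene (100 °C) transesterifies the β-keto lactone through its acylketene to the allyl β-keto ester F5, with C14–OH free. Pd(PPh3)4 (cat.) and morpholine (THF, rt; zerovalent palladium) then remove the allyl ester with loss of CO2 under neutral conditions, which comes back to the route at 17.

**Further compounds**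

F1 | step 7 | paraconic ester: methyl 2-[3-methyl-1-(5-oxo-3-vinyltetrahydrofuran-3-yl)... side chain of 11]-5-oxotetrahydrofuran-3-carboxylate (2,3-trans) | C=C[C@@]1(COC(=O)C1)[C@@H]([C@H]2OC(=O)C[C@@H]2C(=O)OC)C(C)=C
F2 | step 9 | 14-O-TBS-8-oxo-13-norelema-1,3-dien-12,6-olide | C=C[C@]1(CO[Si](C)(C)C(C)(C)C)CC(=O)[C@H]2CC(=O)O[C@@H]2[C@H]1C(C)=C
F3 | step 9 | 14-O-TBS-8β-hydroxy-13-norelema-1,3-dien-12,6-olide | C=C[C@]1(CO[Si](C)(C)C(C)(C)C)C[C@@H](O)[C@H]2CC(=O)O[C@@H]2[C@H]1C(C)=C
F4 | step 9 | 8β-trifluoromethanesulfonate of F3 | C=C[C@]1(CO[Si](C)(C)C(C)(C)C)C[C@@H](OS(=O)(=O)C(F)(F)F)[C@H]2CC(=O)O[C@@H]2[C@H]1C(C)=C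
F5 | step 8 | allyl β-keto ester (allyl 14-hydroxy-8-oxo-13-norelema-1,3-dien-12,6-olide-9-carboxylate) | C=C[C@]1(CO)[C@@H](C(=O)OCC=C)C(=O)[C@H]2CC(=O)O[C@@H]2[C@H]1C(C)=C
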